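**Plan**
- Retrosynthetic cuts, in this order: the C3–CH2 bond to the catechol benzyl group (enediolate alkylation); the lactone C5–O1 bond (ring closure); the C2–C3 bond (carboxyl carbon from chloroform); the CH2 of a cyclopropane (Simmons–Smith).
- Enabling feature: C4 carries both the lactone CH2 (C5) and the benzylic CH2 of the 3,4-dimethoxybenzyl group. Joined to each other, these two carbons and C4 form a cyclopropane conjugated to the electron-rich dimethoxyphenyl ring, and the carboxyl group on C3 sits two atoms from C5.
- Forward order: the cyclopropane ring is made first (step 1) and its side chain is grown to a cyclopropyl glycolic acid (steps 2–4). The lactone ring then arises by oxidative, strain-releasing opening of the cyclopropane (step 5), the second benzyl group is put on C3 (step 6), and the catechol is freed (step 7).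
- Stereochemistry: C4 comes from the (1R,2R)-cyclopropane set by the chiral dioxaborolane in step 1 and is not touched again. C3 is carried as a mixture of epimers through 4–8 and is set in step 6 by alkylation of the planar enediolate on the face opposite the C4 benzyl group.

Key step: step 5

**Step 1**
Reactants: 1 (E)-3-(3,4-dimethoxyphenyl)prop-2-en-1-ol
Product: 2 [(1R,2R)-2-(3,4-dimethoxyphenyl)cyclopropyl]methanol
Conditions: Et2Zn, CH2I2, DME, CH2Cl2, −10 °C (gives Zn(CH2I)2); then 1 and (4S,5S)-2-butyl-N,N,N',N'-tetramethyl-1,3,2-dioxaborolane-4,5-dicarboxamide (1.2 equiv), −10 °C to rt; aq. NH4Cl, then aq. KOH wash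
Reagents that add atoms: diiodomethane, ICI
Why: Simmons–Smith cyclopropanation in its Charette form: the zinc alkoxide of 1 binds the chiral dioxaborolane, which should direct CH2 transfer from Zn(CH2I)2 to one face of the E-alkene, so the trans relationship is carried over stereospecifically and the (4S,5S) controller should give the (1R,2R) ring, the mirror image of what the (4R,5R) controller is known to give with E-cinnamyl alcohols.

**Step 2**
Reactants: 2 [(1R,2R)-2-(3,4-dimethoxyphenyl)cyclopropyl]methanol
Product: 3 (1R,2R)-2-(3,4-dimethoxyphenyl)cyclopropane-1-carbaldehyde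
Conditions: TEMPO (10 mol%), PhI(OAc)2 (1.1 equiv), CH2Cl2, rt
Reagents that add atoms: none
Why: Oxoammonium (TEMPO) oxidation of a primary alcohol stops at the aldehyde under these mild conditions and should leave the electron-rich arylcyclopropane and both ring stereocentres untouched.

**Step 3**
Reactants: 3 (1R,2R)-2-(3,4-dimethoxyphenyl)cyclopropane-1-carbaldehyde
Product: 4 2,2,2-trichloro-1-[(1R,2R)-2-(3,4-dimethoxyphenyl)cyclopropyl]ethan-1-ol (both carbinol epimers)
Conditions: CHCl3 (reagent and solvent), DBU (1 equiv), 0 °C to rt
Reagents that add atoms: chloroform, ClC(Cl)Cl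
Why: Base-mediated addition of the trichloromethyl anion (from CHCl3 and DBU) to an aldehyde that does not readily enolise should give the trichloromethyl carbinol, whose new carbinol centre is formed without control and needs none.

**Step 4**
Reactants: 4 2,2,2-trichloro-1-[(1R,2R)-2-(3,4-dimethoxyphenyl)cyclopropyl]ethan-1-ol
Product: 7 2-[(1R,2R)-2-(3,4-dimethoxyphenyl)cyclopropyl]-2-hydroxyacetic acid (both C-2 epimers), via gem-dichloroepoxide 5 (not isolated), via hydroxy acyl chloride 6 (not isolated)
Conditions: NaOH (aq., 5 equiv), DME, 0 °C to rt; then cold dilute HCl to pH 3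
Reagents that add atoms: sodium hydroxide, [Na+].[OH-]
Why: Jocic reaction: the alkoxide should close onto the CCl3 carbon to give the gem-dichloroepoxide 5, hydroxide should open it at the carbinol carbon by SN2 to the hydroxy acyl chloride 6, and this is hydrolysed to the carboxylate, the configuration at this carbon being of no consequence because step 6 makes it planar.

**Step 5**
Reactants: 7 2-[(1R,2R)-2-(3,4-dimethoxyphenyl)cyclopropyl]-2-hydroxyacetic acid
Product: 8 (4S)-4-[(3,4-dimethoxyphenyl)methyl]-3-hydroxyoxolan-2-one (both C-3 epimers)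
Conditions: 9-mesityl-3,6-di-tert-butyl-10-phenylacridinium tetrafluoroborate (5 mol%), PhSSPh (10 mol%), degassed ClCH2CH2Cl, no base, 450 nm LEDs, rt
Reagents that add atoms: none
Why: Proposed new method: the excited acridinium should oxidise the dimethoxyphenyl ring of 7 to its radical cation, which weakens the two cyclopropane bonds to the benzylic carbon; the carboxyl oxygen, held on C3 two atoms away, then attacks the ring CH2 on the side opposite the benzylic carbon (three-electron SN2), the CH2–benzylic bond breaks with release of ring strain, the benzylic radical takes a hydrogen atom from PhSH, and PhS• returns the acridine radical to the acridinium, so the step is a redox-neutral isomerisation. The closest known reaction types are the acridinium/thiol anti-Markovnikov hydrolactonisation of alkenoic acids through alkene radical cations and the intermolecular nucleophilic ring-opening hydrofunctionalisation of arylcyclopropane radical cations. The five-membered lactone closes with the C4–CH2 bond of the three-membered ring inside the new ring and the breaking bond outside it, the same mode as the 5-endo iodolactonisation of β,γ-unsaturated acids (exo with respect to the bond that breaks). No new stereocentre is formed: C4 should keep the configuration set in step 1 because none of its four bonds is broken in the arene-centred, ring-closed radical cation, and the epimer mixture at C3 is simply carried through. The step needs attack at the ring CH2 and not at the ring CH (which would give a strained β-lactone) or at the benzylic carbon (which would leave a non-stabilised radical), and it needs the acid to stay protonated so that it is not oxidised and decarboxylated; ring size, radical stability and the absence of base should secure this.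

**Step 6**
Reactants: 8 (4S)-4-[(3,4-dimethoxyphenyl)methyl]-3-hydroxyoxolan-2-one; 9 4-(chloromethyl)-1,2-bis(benzyloxy)benzene
Product: 11 (3S,4S)-3-{[3,4-bis(benzyloxy)phenyl]methyl}-4-[(3,4-dimethoxyphenyl)methyl]-3-hydroxyoxolan-2-one, via dilithium enediolate 10 (not isolated)
Conditions: LiN(SiMe3)2 (2.3 equiv), THF/DMPU, −78 °C; then 9, −78 to −20 °C; aq. NH4Cl
Reagents that add atoms: none
Why: Alkylation of an α-hydroxy lactone dianion: both epimers of 8 give the same planar enediolate 10, and the benzylic chloride should enter on the ring face opposite the C4 dimethoxybenzyl group, which places the new benzyl group trans to it and the hydroxyl cis, that is (3S).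

**Step 7**
Reactants: 11 (3S,4S)-3-{[3,4-bis(benzyloxy)phenyl]methyl}-4-[(3,4-dimethoxyphenyl)methyl]-3-hydroxyoxolan-2-one
Product: 12 (3S,4S)-3-[(3,4-dihydroxyphenyl)methyl]-4-[(3,4-dimethoxyphenyl)methyl]-3-hydroxyoxolan-2-one
Conditions: H2 (1 atm), Pd/C, EtOAc/EtOH, rt
Reagents that add atoms: none
Why: Hydrogenolysis of aryl benzyl ethers over palladium should free the catechol, while the lactone, the tertiary alcohol, the methyl ethers and both stereocentres carry no bond that is cleaved under these conditions.

**Compound list**
1 | (E)-3-(3,4-dimethoxyphenyl)prop-2-en-1-ol (3,4-dimethoxycinnamyl alcohol) | COc1ccc(/C=C/CO)cc1OC | starting material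
2 | [(1R,2R)-2-(3,4-dimethoxyphenyl)cyclopropyl]methanol | OC[C@@H]1C[C@H]1c1ccc(OC)c(OC)c1 | intermediate
3 | (1R,2R)-2-(3,4-dimethoxyphenyl)cyclopropane-1-carbaldehyde | O=C[C@@H]1C[C@H]1c1ccc(OC)c(OC)c1 | intermediate
4 | 2,2,2-trichloro-1-[(1R,2R)-2-(3,4-dimethoxyphenyl)cyclopropyl]ethan-1-ol, both epimers at the carbinol carbon | OC([C@@H]1C[C@H]1c1ccc(OC)c(OC)c1)C(Cl)(Cl)Cl | intermediate
5 | 2,2-dichloro-3-[(1R,2R)-2-(3,4-dimethoxyphenyl)cyclopropyl]oxirane, formed in the flask and not isolated | ClC1(Cl)OC1[C@@H]1C[C@H]1c1ccc(OC)c(OC)c1 | intermediate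
6 | 2-[(1R,2R)-2-(3,4-dimethoxyphenyl)cyclopropyl]-2-hydroxyacetyl chloride, formed in the flask and not isolated | OC(C(=O)Cl)[C@@H]1C[C@H]1c1ccc(OC)c(OC)c1 | intermediate
7 | 2-[(1R,2R)-2-(3,4-dimethoxyphenyl)cyclopropyl]-2-hydroxyacetic acid, both epimers at C-2 | OC(C(=O)O)[C@@H]1C[C@H]1c1ccc(OC)c(OC)c1 | intermediate
8 | (4S)-4-[(3,4-dimethoxyphenyl)methyl]-3-hydroxyoxolan-2-one, both epimers at C-3 | COc1ccc(C[C@H]2COC(=O)C2O)cc1OC | intermediate
9 | 4-(chloromethyl)-1,2-bis(benzyloxy)benzene (3,4-bis(benzyloxy)benzyl chloride) | ClCc1ccc(OCc2ccccc2)c(OCc2ccccc2)c1 | starting material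
10 | dilithium (4S)-4-[(3,4-dimethoxyphenyl)methyl]-4,5-dihydrofuran-2,3-bis(olate), formed in the flask and not isolated | [Li+].[Li+].COc1ccc(C[C@H]2COC([O-])=C2[O-])cc1OC | intermediate
11 | (3S,4S)-3-{[3,4-bis(benzyloxy)phenyl]methyl}-4-[(3,4-dimethoxyphenyl)methyl]-3-hydroxyoxolan-2-one | COc1ccc(C[C@H]2COC(=O)[C@]2(O)Cc2ccc(OCc3ccccc3)c(OCc3ccccc3)c2)cc1OC | intermediate
12 | (3S,4S)-3-[(3,4-dihydroxyphenyl)methyl]-4-[(3,4-dimethoxyphenyl)methyl]-3-hydroxyoxolan-2-one | COc1ccc(C[C@H]2COC(=O)[C@]2(O)Cc2ccc(O)c(O)c2)cc1OC | target

**Step count**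
Total: 7 steps. Longest linear sequence: 7 steps (1 to 12); compound 9 is bought.

**Steps most likely to fail**

Step 5 (Proposed new method). What may go wrong: the radical cation may stay too arene-centred to be attacked at the ring CH2; reversible opening of the bond between C4 and the benzylic carbon may erode the C4 configuration; or oxidation of the α-hydroxy acid may lead to loss of CO2. The fallback uses known chemistry only, sets out from 1 and comes back at 8. The alkene of 1 is hydrogenated (H2, Pd/C, EtOAc) to 3-(3,4-dimethoxyphenyl)propan-1-ol F1, which is oxidised (TEMPO, PhI(OAc)2, CH2Cl2) to 3-(3,4-dimethoxyphenyl)propanal F2. An enamine cross-aldol reaction of F2 with ethyl glyoxylate, catalysed by a diarylprolinol (α,α-bis[3,5-bis(trifluoromethyl)phenyl]pyrrolidin-2-ylmethanol, the R enantiomer expected by analogy with D-proline), should give ethyl (3R)-4-(3,4-dimethoxyphenyl)-3-formyl-2-hydroxybutanoate F3, in which the catalyst sets the later C4. Immediate reduction with NaBH4 in EtOH at 0 °C should give ethyl (3S)-4-(3,4-dimethoxyphenyl)-2-hydroxy-3-(hydroxymethyl)butanoate F4, which should lactonise with a trace of TsOH to 8.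

Step 4. What may go wrong: ionisation of the dichloroepoxide at the carbon next to the donor-substituted cyclopropane, with opening of the three-membered ring (cyclopropylcarbinyl to homoallyl), may compete with SN2 attack by hydroxide. The fallback sets out from 3 and comes back at 7. Wittig methylenation of 3 (Ph3P=CH2, THF, 0 °C) should give 4-[(1R,2S)-2-ethenylcyclopropyl]-1,2-dimethoxybenzene F5. Dihydroxylation of the vinyl group (OsO4 cat., NMO, acetone/water) should give 1-[(1R,2R)-2-(3,4-dimethoxyphenyl)cyclopropyl]ethane-1,2-diol F6. Selective oxidation of the primary alcohol (TEMPO cat., NaClO2, NaOCl cat., pH 6.7 phosphate buffer, MeCN) should then give 7 without a cationic intermediate next to the ring.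

Step 6. What may go wrong: C-alkylation of the hindered enediolate by the benzylic chloride may be slow, with competing O-benzylation of the alkoxide. The fallback sets out from 8 and comes back at 12. The enediolate 10 is trapped at −78 °C with the more reactive 3,4-bis(benzyloxy)benzaldehyde in an aldol addition, again anti to the C4 benzyl group, to give (3R,4S)-3-{[3,4-bis(benzyloxy)phenyl](hydroxy)methyl}-4-[(3,4-dimethoxyphenyl)methyl]-3-hydroxyoxolan-2-one F7 as a mixture at the benzylic carbinol. Hydrogenolysis (H2, Pd/C, EtOH/AcOH) should then remove the benzylic hydroxyl and both benzyl ethers in one operation to give 12.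

**Further compounds**
F1 | step 5 | 3-(3,4-dimethoxyphenyl)propan-1-ol | COc1ccc(CCCO)cc1OC
F2 | step 5 | 3-(3,4-dimethoxyphenyl)propanal | COc1ccc(CCC=O)cc1OC
F3 | step 5 | ethyl (3R)-4-(3,4-dimethoxyphenyl)-3-formyl-2-hydroxybutanoate | COc1ccc(C[C@H](C(O)C(=O)OCC)C=O)cc1OC
F4 | step 5 | ethyl (3S)-4-(3,4-dimethoxyphenyl)-2-hydroxy-3-(hydroxymethyl)butanoate | COc1ccc(C[C@H](C(O)C(=O)OCC)CO)cc1OC
F5 | step 4 | 4-[(1R,2S)-2-ethenylcyclopropyl]-1,2-dimethoxybenzene | C=C[C@@H]1C[C@H]1c1ccc(OC)c(OC)c1
F6 | step 4 | 1-[(1R,2R)-2-(3,4-dimethoxyphenyl)cyclopropyl]ethane-1,2-diol | OCC(O)[C@@H]1C[C@H]1c1ccc(OC)c(OC)c1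
F7 | step 6 | (3R,4S)-3-{[3,4-bis(benzyloxy)phenyl](hydroxy)methyl}-4-[(3,4-dimethoxyphenyl)methyl]-3-hydroxyoxolan-2-one | COc1ccc(C[C@H]2COC(=O)[C@]2(O)C(O)c2ccc(OCc3ccccc3)c(OCc3ccccc3)c2)cc1OC
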